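The target appears alongside its isomer in both earlier runs, and this flask, charged with 0.0780 M coupling partner, is read here through the ratio c(target)/c(isomer of the product).

| flask | substrate | coupling partner | remark | time |
|---|---|---|---|---|
| north | 0.065 M | 0.11 M | run made earlier |  |
| south-east | 0.065 M | 0.17 M | run made earlier |  |
| flask | 0.065 M | 0.0780 M |  | 12 d |

- north (time / d: target / %, isomer of the product / %): 1.25: 53.1, 23.3; 3.00: 54.7, 22.3; 6.00: 51.9, 20.7; 10.0: 49.3, 20.2
- south-east (time / d: target / %, isomer of the product / %): 0.833: 59.4, 24.7; 1.67: 60.1, 25.8; 4.00: 60.0, 24.9; 10.0: 57.5, 23.0

(readings scatter by 0.5 percentage points)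

- ratio of target to isomer of the product at 4.0 min
- ratio of target to isomer of the product at 12 d
- which of target and isomer of the product there is more of at 12 d

The earliest rows of the two tables, pooled, give a first answer: total target over total isomer of the product is 2.34. Putting it back into the last rows, at 10.0 d, the mean isomer of the product there predicts 50.6% target, yet the mean target read is 53.4%. That gap of 2.8 percentage points stands against a scatter of 0.5 points per reading, so the readings speak against carrying the early ratio to late times.

The second round therefore pools the last rows and gives the late ratio, total target over total isomer of the product at 10.0 d: 2.47. Taken singly, the last rows give 2.44 in the north run and 2.50 in the south-east run, a difference within the scatter of such ratios.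

This reckoning commits to the late ratio at 12 d, with the target ahead. At 4.0 min it takes the early ratio or a little under, since the late ratio read stands above the early one.

The forecast gives 2.35 at 4.0 min and 2.5 at 12 d, with target leading, and allows for “a slight upward drift”.

The flask gives 2.17 at 4.0 min and 2.47 at 12 d, with 40.1% target against 16.2% isomer of the product.

    substrate + coupling partner ⇌ isomer of the product (K = 26.0 M⁻¹, k = 0.690 M⁻¹ h⁻¹)
    substrate + target → side product (k = 0.0600 M⁻¹ h⁻¹)
    substrate + coupling partner ⇌ target (K = 66.0 M⁻¹, k = 1.50 M⁻¹ h⁻¹)
    substrate ⇌ dormant form (K = 0.380, k = 0.0540 h⁻¹)

The ratio of rate constants, the kinetic selectivity factor, is 2.17, and that of equilibrium constants is 2.54. In this flask, the late ratio times the isomer of the product gives 40.0% target. In the neighbour charged with 0.047 M coupling partner, the late ratio times its 11.3% isomer of the product gives 27.9%, and that neighbour holds 27.3% target.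

Readings and results are calculated from invented constants, noise included.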